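**Strategy.** The ten-membered carbocycle (C1–C10, germacrane numbering; C4=C5 carries the butenolide carbonyl C15, C3 the isobutyrate) is made by one-carbon ring expansion. Everything rests on the unit C3(O)–C4(X)=C5, whose ring bonds are trans: it is the signature of silver-promoted opening of a gem-dibromocyclopropane. The precursor is a nine-membered cis-cycloalkene (C3=C5, from RCM) trans-fused to the C7–C8 γ-lactone and capped with CBr2. In one operation the key step inserts C4 into the ring, sets the E-alkene, installs the C3 isobutyrate with defined configuration and leaves C4–Br for carbonylative closure of the butenolide onto O6.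

Key step: step 13

Numbering remark: target (germacrane) numbering is used throughout: ring C1–C10; C11(=C13)–C12(=O)–O on C7/C8; C14 = CH2OH on C10; C15 = butenolide carbonyl on C4, closed onto O6. TBS = tert-butyldimethylsilyl.

The enantiomer of Tol-BINAP used with CuI in step 2 is chosen to deliver the Grignard reagent to the face of enoate 3 that gives (3R)-5.

Step 1
Reactants: 1 (tert-butyldimethylsilyloxy)acetaldehyde; 2 methyl (triphenylphosphoranylidene)acetate
Product: 3 methyl (E)-4-(tert-butyldimethylsilyloxy)but-2-enoate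
Conditions: CH2Cl2, rt
Reagents that add atoms: none
Why: Wittig olefination with a stabilised ylide should give the E-enoate.

Step 2
Reactants: 3 methyl (E)-4-(tert-butyldimethylsilyloxy)but-2-enoate; 4 but-3-enylmagnesium bromide
Product: 5 methyl (3R)-3-[(tert-butyldimethylsilyloxy)methyl]hept-6-enoate
Conditions: CuI (2 mol %), Tol-BINAP (3 mol %) as the single enantiomer leading to (3R)-5, t-BuOMe, −40 °C; aq. NH4Cl
Reagents that add atoms: none
Why: Copper(I)/Tol-BINAP-catalysed asymmetric conjugate addition of the Grignard reagent to the E-enoate, the chiral ligand selecting the β-face and setting C10 (R).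

Step 3
Reactants: 5 methyl (3R)-3-[(tert-butyldimethylsilyloxy)methyl]hept-6-enoate
Product: 6 (3R)-3-[(tert-butyldimethylsilyloxy)methyl]hept-6-enal
Conditions: DIBAL-H, CH2Cl2, −78 °C; Rochelle salt
Reagents that add atoms: none
Why: Partial ester reduction: at −78 °C DIBAL-H should stop at the aluminium hemiacetal, which releases the aldehyde on work-up.

Step 4
Reactants: 7 (S)-4-benzyl-1,3-oxazolidin-2-one; 8 methyl 4-chloro-4-oxobutanoate
Product: 9 methyl 4-[(4S)-4-benzyl-2-oxo-1,3-oxazolidin-3-yl]-4-oxobutanoate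
Conditions: n-BuLi, THF, −78 °C; then 8, −78 → 0 °C
Reagents that add atoms: none
Why: N-Acylation of the lithiated oxazolidinone by the acid chloride.

Step 5
Reactants: 9 methyl 4-[(4S)-4-benzyl-2-oxo-1,3-oxazolidin-3-yl]-4-oxobutanoate; 6 (3R)-3-[(tert-butyldimethylsilyloxy)methyl]hept-6-enal
Product: 11 trans-lactone imide (4S)-4-benzyl-3-{[(2R,3S)-2-{(2R)-2-[(TBSO)methyl]hex-5-enyl}-5-oxooxolan-3-yl]carbonyl}-1,3-oxazolidin-2-one, via syn-aldol hydroxy ester 10 (not isolated)
Conditions: Bu2BOTf, iPr2NEt, CH2Cl2, −78 → 0 °C; pH 7 buffer, H2O2, MeOH; then PPTS (cat.), PhMe, 50 °C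
Reagents that add atoms: none
Why: Evans syn-aldol: the Z-boron enolate of the imide should react through a Zimmerman–Traxler chair on the face away from the benzyl group, setting C7 and C8 (syn), and the γ-hydroxy methyl ester then closes under mild acid to the trans-β,γ-disubstituted lactone.

Step 6
Reactants: 11 trans-lactone imide
Product: 12 S-ethyl (2R,3S)-2-{(2R)-2-[(TBSO)methyl]hex-5-enyl}-5-oxooxolane-3-carbothioate
Conditions: EtSH (3 equiv), n-BuLi (0.3 equiv), THF, 0 °C
Reagents that add atoms: ethanethiol CCS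
Why: Thiolate acyl substitution at the exocyclic imide carbonyl (the most electrophilic acyl group) should give the thioester and release the auxiliary, the lactone being spared and C7 staying in its thermodynamically preferred trans arrangement.

Step 7
Reactants: 12 S-ethyl thioester
Product: 13 (4S,5R)-5-{(2R)-2-[(TBSO)methyl]hex-5-enyl}-4-(prop-2-enoyl)oxolan-2-one
Conditions: Bu3SnCH=CH2, Pd2(dba)3 (cat.), P(2-furyl)3, copper(I) diphenylphosphinate (1.3 equiv), THF, 50 °C
Reagents that add atoms: tributyl(vinyl)stannane C=C[Sn](CCCC)(CCCC)CCCC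
Why: Pd-catalysed, Cu(I)-mediated thioester–organostannane coupling (Liebeskind–Srogl ketone synthesis) should give the vinyl ketone under neutral conditions that neither epimerise C7 nor eliminate the β-acyloxy group.

Step 8
Reactants: 13 vinyl ketone
Product: 14 (4R,5R)-4-[(1R)-1-hydroxyprop-2-enyl]-5-{(2R)-2-[(TBSO)methyl]hex-5-enyl}oxolan-2-one
Conditions: NaBH4, CeCl3·7H2O, MeOH, −78 °C
Reagents that add atoms: none
Why: Luche conditions should give clean 1,2-reduction of the vinyl ketone, hydride adding in the Felkin–Anh sense anti to the C8 branch of the lactone ring to set C6 (R, 1,3-anti to O8).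

Step 9
Reactants: 14 allylic alcohol
Product: 15 (4S,5R)-4-[(1R)-1-(TBSO)prop-2-enyl]-5-{(2R)-2-[(TBSO)methyl]hex-5-enyl}oxolan-2-one
Conditions: TBSOTf, 2,6-lutidine, CH2Cl2, −78 → 0 °C
Reagents that add atoms: tert-butyldimethylsilyl triflate CC(C)(C)[Si](C)(C)OS(=O)(=O)C(F)(F)F
Why: Silylation of the secondary allylic alcohol with a silyl triflate and a hindered base.

Step 10
Reactants: 15 bis-silyl diene lactone
Product: 16 (3aS,4R,5Z,9R,10aR)-4-(TBSO)-9-[(TBSO)methyl]-3,3a,4,7,8,9,10,10a-octahydrocyclonona[b]furan-2-one (nine-membered ring C3=C5–C6–C7–C8–C9–C10–C1–C2)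
Conditions: Grubbs II (10 mol %), CH2Cl2 (1 mM), 40 °C
Reagents that add atoms: none
Why: Ring-closing metathesis of the two terminal alkenes at high dilution should close the nine-membered ring, which can hold only the cis C3=C5 alkene, the trans-lactone and the C6/C10 substituents restricting the chain conformations.

Step 11
Reactants: 16 cis-cyclononene lactone
Product: 17 gem-dibromocyclopropane (CBr2 = C4 bridging C3 and C5, cis-fused, on the alkene face anti to the C6–C7 bond)
Conditions: PhHgCBr3 (2 equiv), benzene, 80 °C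
Reagents that add atoms: phenyl(tribromomethyl)mercury BrC(Br)(Br)[Hg]c1ccccc1
Why: Thermal release of dibromocarbene from the Seyferth reagent under neutral conditions (lactone spared) and cis-stereospecific [2+1] addition to the only alkene, expected on the peripheral face anti to the C6–C7 bond (C6–H eclipsing the alkene to avoid A1,3 strain, the silyloxy group outside), which fixes C3 and C5 of the cyclopropane.

Step 12
Reactants: 17 gem-dibromocyclopropane
Product: 18 Mannich base (17 with CH2NMe2 on C11, trans to the C7–C6 bond)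
Conditions: LDA, THF, −78 °C; Me2N+=CH2 I−, −78 → 0 °C
Reagents that add atoms: Eschenmoser's salt (N,N-dimethylmethyleneiminium iodide) C=[N+](C)C.[I-]
Why: The kinetic lithium enolate of the lactone (C11) should add to the iminium salt (Mannich reaction) anti to the C7 substituent; the amine masks the α-methylene group through the later palladium step, and the C11 configuration is erased in step 16.

Step 13
Reactants: 18 Mannich base
Product: 19 ring-expanded (3S)-isobutyrate (ten-membered ring; 4-bromo; C4=C5 with C3 and C6 trans, i.e. Br cis to C6; 6-OTBS; 14-OTBS; 11-CH2NMe2; 12,8-lactone)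
Conditions: AgO2CCHMe2 (3 equiv), Me2CHCO2H/CH2Cl2 (1:3), rt → 40 °C, dark; aq. NaHCO3
Reagents that add atoms: silver(I) isobutyrate CC(C)C(=O)[O-].[Ag+]
Why: Ag+ abstracts the exo bromide of the cis-fused dibromocyclopropane while the C3–C5 σ-bond opens by two-electron disrotatory electrocyclic cleavage, the ring carbons C2 and C6 turning outward, so that C4 enters the carbocycle (9 → 10) and a trans-configured 2-bromoallyl cation over C3–C4–C5 results, which isobutyrate captures at C3. The closest known reaction type is the silver-assisted solvolytic ring expansion of gem-dihalobicyclo[n.1.0]alkanes to (E)-2-bromocycloalk-2-enyl acetates, alcohols and ethers in medium rings. No ring is closed: the cyclopropane is opened and the nine-membered ring is enlarged by one carbon. The new stereocentre C3 (S) should be set stereospecifically, the nucleophile entering on the exo face (the face the bromide leaves, the ring chain covering the other) with inversion at C3, so that its configuration is relayed from the cyclopropane made in step 11. The step needs loss of the exo rather than the endo bromide (trans, not cis, ring alkene), which the medium ring and the exposed exo bromide should secure, and attack at C3 rather than C5, which the inductively withdrawing C6–OTBS group and the hindrance next to C6 should secure; the protonated amine and the silyl ethers are spectators.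

Step 14
Reactants: 19 ring-expanded bromo isobutyrate
Product: 20 diol (19 with free C6–OH and C14–OH)
Conditions: HF·pyridine, THF/pyridine, 0 °C → rt
Reagents that add atoms: none
Why: Fluoride-driven desilylation should cleave both silyl ethers while the allylic ester, vinyl bromide, lactone and amine are inert.

Step 15
Reactants: 20 diol
Product: 21 bis-lactone amine (target skeleton with H and CH2NMe2 on C11 in place of the methylene)
Conditions: Pd(PPh3)4 (10 mol %), CO (3 atm), Et3N, MeCN, 60 °C
Reagents that add atoms: carbon monoxide [C-]#[O+]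
Why: Pd(0) oxidative addition into the C4–Br bond, CO insertion and capture of the acyl-palladium by the cis-disposed C6 hydroxyl (carbonylative lactonisation) should close the butenolide; the remote C14 hydroxyl cannot reach the acyl group, and C6 keeps its configuration.

Step 16
Reactants: 21 bis-lactone amine
Product: 23 CNP0332805.1 (target), via methiodide 22 (not isolated)
Conditions: MeI, THF, rt; then aq. NaHCO3/EtOAc, rt
Reagents that add atoms: none
Why: Exhaustive N-methylation and E1cB (Hofmann-type) loss of trimethylamine from the β-ammonio lactone under bicarbonate should unveil the α-methylene lactone, the standard last step for Mannich-masked methylene lactones, and removes the C11 stereocentre.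

**Compound list**

1 | (tert-butyldimethylsilyloxy)acetaldehyde | O=CCO[Si](C)(C)C(C)(C)C | starting material
2 | methyl (triphenylphosphoranylidene)acetate | COC(=O)C=P(c1ccccc1)(c1ccccc1)c1ccccc1 | starting material
3 | methyl (E)-4-(tert-butyldimethylsilyloxy)but-2-enoate | COC(=O)/C=C/CO[Si](C)(C)C(C)(C)C | intermediate
4 | but-3-enylmagnesium bromide | C=CCC[Mg]Br | starting material
5 | methyl (3R)-3-[(tert-butyldimethylsilyloxy)methyl]hept-6-enoate | COC(=O)C[C@H](CO[Si](C)(C)C(C)(C)C)CCC=C | intermediate
6 | (3R)-3-[(tert-butyldimethylsilyloxy)methyl]hept-6-enal | O=CC[C@H](CO[Si](C)(C)C(C)(C)C)CCC=C | intermediate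
7 | (S)-4-benzyl-1,3-oxazolidin-2-one | O=C1N[C@@H](Cc2ccccc2)CO1 | starting material
8 | methyl 4-chloro-4-oxobutanoate | COC(=O)CCC(Cl)=O | starting material
9 | methyl 4-[(4S)-4-benzyl-2-oxo-1,3-oxazolidin-3-yl]-4-oxobutanoate | COC(=O)CCC(=O)N1[C@@H](Cc2ccccc2)COC1=O | intermediate
10 | methyl (3S,4R,6R)-3-{[(4S)-4-benzyl-2-oxo-1,3-oxazolidin-3-yl]carbonyl}-4-hydroxy-6-[(TBSO)methyl]dec-9-enoate (syn-aldol hydroxy ester) | COC(=O)C[C@H](C(=O)N1[C@@H](Cc2ccccc2)COC1=O)[C@H](O)C[C@H](CO[Si](C)(C)C(C)(C)C)CCC=C | intermediate (not isolated)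
11 | (4S)-4-benzyl-3-{[(2R,3S)-2-{(2R)-2-[(TBSO)methyl]hex-5-enyl}-5-oxooxolan-3-yl]carbonyl}-1,3-oxazolidin-2-one (trans-lactone imide) | O=C1C[C@H](C(=O)N2[C@@H](Cc3ccccc3)COC2=O)[C@@H](C[C@H](CO[Si](C)(C)C(C)(C)C)CCC=C)O1 | intermediate
12 | S-ethyl (2R,3S)-2-{(2R)-2-[(TBSO)methyl]hex-5-enyl}-5-oxooxolane-3-carbothioate | O=C1C[C@H](C(=O)SCC)[C@@H](C[C@H](CO[Si](C)(C)C(C)(C)C)CCC=C)O1 | intermediate
13 | (4S,5R)-5-{(2R)-2-[(TBSO)methyl]hex-5-enyl}-4-(prop-2-enoyl)oxolan-2-one | O=C1C[C@H](C(=O)C=C)[C@@H](C[C@H](CO[Si](C)(C)C(C)(C)C)CCC=C)O1 | intermediate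
14 | (4R,5R)-4-[(1R)-1-hydroxyprop-2-enyl]-5-{(2R)-2-[(TBSO)methyl]hex-5-enyl}oxolan-2-one | O=C1C[C@H]([C@H](O)C=C)[C@@H](C[C@H](CO[Si](C)(C)C(C)(C)C)CCC=C)O1 | intermediate
15 | (4S,5R)-4-[(1R)-1-(TBSO)prop-2-enyl]-5-{(2R)-2-[(TBSO)methyl]hex-5-enyl}oxolan-2-one | O=C1C[C@H]([C@H](O[Si](C)(C)C(C)(C)C)C=C)[C@@H](C[C@H](CO[Si](C)(C)C(C)(C)C)CCC=C)O1 | intermediate
16 | (3aS,4R,5Z,9R,10aR)-4-(TBSO)-9-[(TBSO)methyl]-3,3a,4,7,8,9,10,10a-octahydrocyclonona[b]furan-2-one | O=C1C[C@@H]2[C@H](O[Si](C)(C)C(C)(C)C)/C=C\CC[C@@H](CO[Si](C)(C)C(C)(C)C)C[C@H]2O1 | intermediate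
17 | gem-dibromocyclopropane of 16 (CBr2 across C3/C5, cis-fused, anti to the C6–C7 bond) | O=C1C[C@@H]2[C@H](O[Si](C)(C)C(C)(C)C)[C@@H]3[C@H](CC[C@@H](CO[Si](C)(C)C(C)(C)C)C[C@H]2O1)C3(Br)Br | intermediate
18 | Mannich base: 17 with CH2NMe2 on C11, trans to the C7–C6 bond | O=C1[C@@H](CN(C)C)[C@@H]2[C@H](O[Si](C)(C)C(C)(C)C)[C@@H]3[C@H](CC[C@@H](CO[Si](C)(C)C(C)(C)C)C[C@H]2O1)C3(Br)Br | intermediate
19 | ring-expanded bromide: ten-membered ring, (3S)-isobutyrate, 4-bromo, C4=C5 with C3/C6 trans (Z by CIP), 6-OTBS, 14-OTBS, 11-CH2NMe2, 12,8-lactone | O=C1[C@@H](CN(C)C)[C@@H]2[C@H](O[Si](C)(C)C(C)(C)C)/C=C(\Br)[C@@H](OC(=O)C(C)C)CC[C@@H](CO[Si](C)(C)C(C)(C)C)C[C@H]2O1 | intermediate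
20 | diol: 19 with free 6-OH and 14-OH | O=C1[C@@H](CN(C)C)[C@@H]2[C@H](O)/C=C(\Br)[C@@H](OC(=O)C(C)C)CC[C@@H](CO)C[C@H]2O1 | intermediate
21 | bis-lactone amine: target with H and CH2NMe2 on C11 | CN(C)C[C@@H]1C(=O)O[C@@H]2C[C@H](CO)CC[C@H](OC(=O)C(C)C)C3=C[C@@H](OC3=O)[C@@H]12 | intermediate
22 | methiodide of 21 (trimethylammonium iodide) | C[N+](C)(C)C[C@@H]1C(=O)O[C@@H]2C[C@H](CO)CC[C@H](OC(=O)C(C)C)C3=C[C@@H](OC3=O)[C@@H]12.[I-] | intermediate (not isolated)
23 | CNP0332805.1, (3S,6R,7S,8R,10R)-14-hydroxy-3-isobutyryloxygermacra-4,11(13)-diene-12,8:15,6-diolide | C=C1C(=O)O[C@@H]2C[C@H](CO)CC[C@H](OC(=O)C(C)C)C3=C[C@@H](OC3=O)[C@@H]12 | target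

**Step count.** Total: 16 steps. Longest linear sequence: 15 steps (steps 1–3, then 5–16); step 4 is the one-step side branch.

**Steps most likely to fail**

1. Step 10 (ring-closing metathesis). Intermolecular metathesis (oligomerisation) may outpace closure of the strained nine-membered ring, and the allylic silyl ether may slow catalyst loading at C5. The fallback sets out from 15 and returns at 16 and forms the C3–C5 bond reductively instead. Ozonolysis of both vinyl groups (O3, CH2Cl2, −78 °C; PPh3) gives the dialdehyde F1. SmI2 in THF at high dilution closes the ring by pinacol coupling to the cis-diol F2. Thiocarbonyldiimidazole converts it into the cyclic thionocarbonate F3. Corey–Winter elimination with P(OMe)3 is syn-stereospecific and should give the cis-alkene 16.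

2. Step 11 (dibromocarbene addition). Facial discrimination may be insufficient, with attack on the alkene face syn to C7; the stereospecific opening would then translate this into the C3 epimer. The fallback sets out from 16 and returns at 19, and it uses the wrong-face adduct instead of discarding it. The diastereomeric dibromocyclopropane F4 is taken through the Mannich reaction of step 12 to the amine F5. Opening with AgClO4 in aqueous acetone (hydroxyl capture) gives the (3R)-bromoallylic alcohol F6. Mitsunobu esterification with isobutyric acid (PPh3, DIAD) inverts C3 and gives 19.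

3. Step 13 (key step). Capture of the bromoallyl cation by the weakly nucleophilic carboxylate may be slow, so that proton loss to a 2-bromo-1,3-diene, attack at C5 or acid-induced desilylation take over. The fallback sets out from 18 and returns at 19 and separates ring expansion from acylation. Opening under the classical hydrolytic conditions (AgClO4, acetone–water, 0 °C) gives the (3S)-bromoallylic alcohol F7. Acylation with isobutyric anhydride (DMAP, Et3N, CH2Cl2) then gives 19.

Further compounds
F1 | step 10 | dialdehyde from ozonolysis of 15 (C5 and C3 as CHO) | O=C1C[C@H]([C@H](O[Si](C)(C)C(C)(C)C)C=O)[C@@H](C[C@H](CO[Si](C)(C)C(C)(C)C)CCC=O)O1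
F2 | step 10 | nine-membered cis-3,5-diol (pinacol product; the two carbinol centres cis, either face) | O=C1C[C@@H]2[C@H](O[Si](C)(C)C(C)(C)C)C(O)C(O)CC[C@@H](CO[Si](C)(C)C(C)(C)C)C[C@H]2O1
F3 | step 10 | cyclic thionocarbonate of F2 | O=C1C[C@@H]2[C@H](O[Si](C)(C)C(C)(C)C)C3OC(=S)OC3CC[C@@H](CO[Si](C)(C)C(C)(C)C)C[C@H]2O1
F4 | step 11 | diastereomeric gem-dibromocyclopropane (CBr2 on the face syn to C7) | O=C1C[C@@H]2[C@H](O[Si](C)(C)C(C)(C)C)[C@H]3[C@@H](CC[C@@H](CO[Si](C)(C)C(C)(C)C)C[C@H]2O1)C3(Br)Br
F5 | step 11 | Mannich base of F4 | O=C1[C@@H](CN(C)C)[C@@H]2[C@H](O[Si](C)(C)C(C)(C)C)[C@H]3[C@@H](CC[C@@H](CO[Si](C)(C)C(C)(C)C)C[C@H]2O1)C3(Br)Br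
F6 | step 11 | (3R)-bromoallylic alcohol (C3 epimer of F7) | O=C1[C@@H](CN(C)C)[C@@H]2[C@H](O[Si](C)(C)C(C)(C)C)/C=C(\Br)[C@H](O)CC[C@@H](CO[Si](C)(C)C(C)(C)C)C[C@H]2O1
F7 | step 13 | (3S)-bromoallylic alcohol (19 with OH in place of the isobutyrate) | O=C1[C@@H](CN(C)C)[C@@H]2[C@H](O[Si](C)(C)C(C)(C)C)/C=C(\Br)[C@@H](O)CC[C@@H](CO[Si](C)(C)C(C)(C)C)C[C@H]2O1
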